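**Retrosynthetic overview**

1. The target is taken back to a ten-membered β-hydroxy ketone (C8 ketone, C10 tertiary alcohol, C13 silyl ether). The last steps are a reagent-controlled C8 reduction, a double acetylation and a desilylation.
2. The key disconnection is C9–C10. The ten-membered ring is closed by a catalyst-controlled aldol-type addition of a 1-ethoxyvinyl group on C7 (its terminal carbon is C9) to the acetyl carbonyl C10 of an open-chain C1/C10 vicinal diketone.
3. Enabling feature: the ring atoms C8(O)–C9H2–C10(O)(CH3)–C1(=O) are an aldol retron in which C10 is the less hindered carbonyl of a 1,2-diketone that can bind a chiral divalent-copper Lewis acid through both oxygens. The butenolide ring (O–C12–C11=C7–C6) carries the two reacting arms on its adjacent atoms C6 and C7.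
4. The substituted butenolide comes from a 3,4-diiodobutenolide by two Stille couplings. The diiodide comes from an epoxy γ-hydroxy ynoate: asymmetric alkynylation of an enal with methyl propiolate sets C6, and a hydroxyl-directed epoxidation sets C4/C5.
5. The enal chain comes from silyl-protected acetoin and an E allylic bromide. Ring order: epoxide (step 9), butenolide (step 10), ten-membered carbocycle (step 15).

Key step: step 15

Remark: C1–C15 are the germacrane positions of the target; the acetoin-derived carbinol is carried as an epimer mixture until step 14 oxidises it, and the sense of induction of the ProPhenol, bis(oxazoline) and oxazaborolidine catalysts is assumed from their accepted models (the antipodal ligand would be used if a model run showed the opposite sense).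

**Route**

Step 1
Reactants: 1 prenyl acetate
Product: 2 (E)-4-hydroxy-3-methylbut-2-en-1-yl acetate
Conditions: SeO2 (cat.), t-BuOOH, salicylic acid (cat.), CH2Cl2, rt
Reagents that add atoms: tert-butyl hydroperoxide CC(C)(C)OO (oxygen atom, relayed by the catalyst selenium dioxide O=[Se]=O)
Why: Riley-type allylic oxidation (ene reaction then [2,3]-shift) hydroxylates the methyl group trans to the acetoxymethyl-bearing carbon, which fixes the E geometry of the later C4=C5 bond; no stereocentre is formed.

Step 2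
Reactants: 2 (E)-4-hydroxy-3-methylbut-2-en-1-yl acetate
Product: 3 (E)-4-bromo-3-methylbut-2-en-1-yl acetate
Conditions: CBr4, PPh3, CH2Cl2, 0 °C
Reagents that add atoms: carbon tetrabromide BrC(Br)(Br)Br
Why: The Appel reaction converts the primary allylic alcohol into the bromide by SN2 displacement at CH2 under cold neutral conditions, so the acetate and the alkene geometry should be kept.

Step 3
Reactants: 4 acetoin
Product: 5 racemic 3-[(tert-butyldimethylsilyl)oxy]butan-2-one
Conditions: TBSCl, imidazole, DMF, rt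
Reagents that add atoms: tert-butyldimethylsilyl chloride CC(C)(C)[Si](C)(C)Cl
Why: Standard imidazole-promoted silylation masks the acyloin hydroxyl for enolate chemistry; the racemic centre is oxidised away later.

Step 4
Reactants: 5 racemic 3-[(tert-butyldimethylsilyl)oxy]butan-2-one; 3 (E)-4-bromo-3-methylbut-2-en-1-yl acetate
Product: 7 (E)-7-[(tert-butyldimethylsilyl)oxy]-3-methyl-6-oxooct-2-en-1-yl acetate, via lithium enolate 6 (not isolated)
Conditions: LDA, THF, −78 °C; then 3, −78 to −20 °C
Reagents that add atoms: none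
Why: Kinetic deprotonation of the α-silyloxy ketone occurs at the methyl group, and SN2 alkylation of this enolate by the allylic bromide (enolate alkylation) forms C2–C3 faster than the enolate attacks the acetate at low temperature.

Step 5
Reactants: 7 (E)-7-[(tert-butyldimethylsilyl)oxy]-3-methyl-6-oxooct-2-en-1-yl acetate
Product: 8 (E)-2-[(tert-butyldimethylsilyl)oxy]-8-hydroxy-6-methyloct-6-en-3-one
Conditions: K2CO3 (cat.), MeOH, 0 °C
Reagents that add atoms: none
Why: Base-catalysed transesterification with methanol frees the allylic alcohol while the silyl ether and ketone are stable.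

Step 6
Reactants: 8 (E)-2-[(tert-butyldimethylsilyl)oxy]-8-hydroxy-6-methyloct-6-en-3-one
Product: 9 (E)-7-[(tert-butyldimethylsilyl)oxy]-3-methyl-6-oxooct-2-enal
Conditions: MnO2, CH2Cl2, rt
Reagents that add atoms: none
Why: Manganese dioxide oxidation is selective for the allylic alcohol and should give the E enal without touching the silyloxy ketone.

Step 7
Reactants: 9 (E)-7-[(tert-butyldimethylsilyl)oxy]-3-methyl-6-oxooct-2-enal; 10 methyl propiolate
Product: 12 methyl (4R,5E)-10-[(tert-butyldimethylsilyl)oxy]-4-hydroxy-6-methyl-9-oxoundec-5-en-2-ynoate, via methylzinc acetylide 11 (not isolated)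
Conditions: Me2Zn, (S,S)-ProPhenol (20 mol%), Ph3PO (cat.), toluene, 4 °C
Reagents that add atoms: none
Why: Dinuclear zinc–ProPhenol-catalysed asymmetric alkynylation of the enal sets the C6 carbinol by catalyst control (4R here, the spatial arrangement that is 6S in the target), and the alkynylzinc does not add to the ketone.

Step 8
Reactants: 12 methyl (4R,5E)-10-[(tert-butyldimethylsilyl)oxy]-4-hydroxy-6-methyl-9-oxoundec-5-en-2-ynoate
Product: 13 methyl (4R,5E)-4,10-dihydroxy-6-methyl-9-oxoundec-5-en-2-ynoate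
Conditions: HF·pyridine, pyridine, THF, 0 °C to rt
Reagents that add atoms: none
Why: Buffered fluoride desilylation frees the acyloin hydroxyl before the acid-sensitive epoxide exists, and the γ-hydroxy ynoate tolerates these non-basic conditions.

Step 9
Reactants: 13 methyl (4R,5E)-4,10-dihydroxy-6-methyl-9-oxoundec-5-en-2-ynoate
Product: 14 methyl (4S)-4-hydroxy-4-[(2R,3R)-3-(4-hydroxy-3-oxopentyl)-3-methyloxiran-2-yl]but-2-ynoate
Conditions: mCPBA, CH2Cl2, 0 °C
Reagents that add atoms: meta-chloroperoxybenzoic acid OOC(=O)c1cccc(Cl)c1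
Why: Hydroxyl-directed peracid epoxidation: allylic 1,3-strain between the C15 methyl and the C6 substituents holds C6–H in the alkene plane, so the C6 hydroxyl delivers oxygen to one face and the threo (4R,5R) epoxide should form, while the electron-poor alkynoate is inert.

Step 10
Reactants: 14 methyl (4S)-4-hydroxy-4-[(2R,3R)-3-(4-hydroxy-3-oxopentyl)-3-methyloxiran-2-yl]but-2-ynoate
Product: 17 5-[(2R,3R)-3-(4-hydroxy-3-oxopentyl)-3-methyloxiran-2-yl]-3,4-diiodofuran-2(5H)-one, via Z-bis(trimethylstannyl) hydroxy ester 15 (not isolated), via bis(trimethylstannyl)butenolide 16 (not isolated)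
Conditions: Me3SnSnMe3, Pd(PPh3)4 (cat.), THF, 65 °C; then I2, 0 °C
Reagents that add atoms: iodine II
Why: Palladium-catalysed syn bis-stannylation of the alkynoate places the ester cis to the C6 hydroxyl so that lactonisation closes the butenolide with the C6–O bond untouched, and iododestannylation then replaces both tin groups with retention.

Step 11
Reactants: 17 5-[(2R,3R)-3-(4-hydroxy-3-oxopentyl)-3-methyloxiran-2-yl]-3,4-diiodofuran-2(5H)-one; 18 tributyl(1-ethoxyvinyl)stannane
Product: 19 4-(1-ethoxyvinyl)-5-[(2R,3R)-3-(4-hydroxy-3-oxopentyl)-3-methyloxiran-2-yl]-3-iodofuran-2(5H)-one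
Conditions: Pd2(dba)3 (cat.), AsPh3, CuI (cat.), NMP, rt
Reagents that add atoms: none
Why: Stille coupling: zerovalent palladium inserts first into the C–I bond β to the lactone carbonyl (C7), as in 3,4-dihalobutenolides, which installs the enol ether that later serves as the C8–C9 nucleophile.

Step 12
Reactants: 19 4-(1-ethoxyvinyl)-5-[(2R,3R)-3-(4-hydroxy-3-oxopentyl)-3-methyloxiran-2-yl]-3-iodofuran-2(5H)-one; 20 (tributylstannyl)methanol
Product: 21 (5S)-4-(1-ethoxyvinyl)-3-(hydroxymethyl)-5-[(2R,3R)-3-(4-hydroxy-3-oxopentyl)-3-methyloxiran-2-yl]furan-2(5H)-one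
Conditions: Pd(PPh3)4 (cat.), dioxane, 80 °C
Reagents that add atoms: none
Why: Stille hydroxymethylation of the remaining α-iodide introduces C13 under neutral conditions that leave the epoxide, enol ether and the base-sensitive C6–H untouched.

Step 13
Reactants: 21 (5S)-4-(1-ethoxyvinyl)-3-(hydroxymethyl)-5-[(2R,3R)-3-(4-hydroxy-3-oxopentyl)-3-methyloxiran-2-yl]furan-2(5H)-one
Product: 22 (5S)-4-(1-ethoxyvinyl)-5-[(2R,3R)-3-(4-hydroxy-3-oxopentyl)-3-methyloxiran-2-yl]-3-{[(triethylsilyl)oxy]methyl}furan-2(5H)-one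
Conditions: TESCl, imidazole, CH2Cl2, −40 °C
Reagents that add atoms: triethylsilyl chloride CC[Si](Cl)(CC)CC
Why: Silylation at low temperature should select the primary C13 hydroxyl over the hindered secondary α-ketol hydroxyl.

Step 14
Reactants: 22 (5S)-4-(1-ethoxyvinyl)-5-[(2R,3R)-3-(4-hydroxy-3-oxopentyl)-3-methyloxiran-2-yl]-3-{[(triethylsilyl)oxy]methyl}furan-2(5H)-one
Product: 23 (5S)-5-[(2R,3R)-3-(3,4-dioxopentyl)-3-methyloxiran-2-yl]-4-(1-ethoxyvinyl)-3-{[(triethylsilyl)oxy]methyl}furan-2(5H)-one
Conditions: Dess–Martin periodinane, pyridine, CH2Cl2, 0 °C to rt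
Reagents that add atoms: none
Why: Dess–Martin oxidation turns the α-ketol into the C1/C10 vicinal diketone under buffered neutral conditions that spare the enol ether, epoxide and silyl ether, and it removes the epimeric centre.

Step 15
Reactants: 23 (5S)-5-[(2R,3R)-3-(3,4-dioxopentyl)-3-methyloxiran-2-yl]-4-(1-ethoxyvinyl)-3-{[(triethylsilyl)oxy]methyl}furan-2(5H)-one
Product: 25 (4R,5R,6S,10R)-4,5-epoxy-10-hydroxy-1,8-dioxo-13-[(triethylsilyl)oxy]germacr-7(11)-en-12,6-olide, via macrocyclic ethyl enol ether 24 (not isolated)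
Conditions: [Cu((R,R)-t-Bu-box)](SbF6)2 (20 mol%; box = 2,2'-isopropylidenebis(4-tert-butyl-2-oxazoline)), CH2Cl2, −40 to 0 °C, 1 mM by slow addition; then THF, aq. pH 5 buffer, 0 °C
Reagents that add atoms: water O
Why: Proposed new method: the chiral divalent-copper bis(oxazoline) Lewis acid binds the C1/C10 vicinal diketone as a five-membered chelate, the electron-rich terminal carbon C9 of the 1-ethoxyvinyl group adds to the activated C10 carbonyl to give an alkoxide/oxocarbenium pair that collapses by proton loss to enol ether 24, and mild aqueous acid hydrolyses 24 to the C8 ketone; the closest known reaction types are the intermolecular bis(oxazoline)copper-catalysed Mukaiyama aldol addition of enol silanes to pyruvates and 2,3-diketones, the aldol-type addition of 2-alkoxypropenes to activated carbonyls, and Lewis-acid-mediated intramolecular Mukaiyama aldol closures of medium rings. The ten-membered carbocycle (C1 to C10) closes in a 10-(enolendo)-exo-trig mode. The new stereocentre C10 (R) is set by the ligand, whose tert-butyl groups shield one face of the planar chelated diketone (catalyst control, by analogy with the sense known for pyruvates). The step needs attack at C10 and not C1 (the acetyl carbonyl is the less hindered one, as in known additions to 2,3-pentanedione), activation of the diketone and not the epoxide (two-point against one-point binding), reaction only at C9 (the enol ether is the sole π-nucleophile and no base is present, so C6–H is untouched), and ring closure in preference to oligomerisation (high dilution, helped by the butenolide, which holds the C6 and C7 arms on adjacent ring atoms).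

Step 16
Reactants: 25 (4R,5R,6S,10R)-4,5-epoxy-10-hydroxy-1,8-dioxo-13-[(triethylsilyl)oxy]germacr-7(11)-en-12,6-olide
Product: 26 (4R,5R,6S,8S,10R)-4,5-epoxy-8,10-dihydroxy-1-oxo-13-[(triethylsilyl)oxy]germacr-7(11)-en-12,6-olide
Conditions: (R)-Me-CBS (20 mol%), catecholborane, toluene, −78 °C
Reagents that add atoms: none
Why: Corey–Bakshi–Shibata reduction: the oxazaborolidine treats the branched alkenyl carbon C7 as the large group and the C9 methylene as the small one and should deliver hydride to the face that gives 8S (1,3-syn to the C10 oxygen, a sense also favoured by boron chelation of the C10 hydroxyl), while the C1 ketone next to the quaternary C10 should react much more slowly.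

Step 17
Reactants: 26 (4R,5R,6S,8S,10R)-4,5-epoxy-8,10-dihydroxy-1-oxo-13-[(triethylsilyl)oxy]germacr-7(11)-en-12,6-olide
Product: 27 (4R,5R,6S,8S,10R)-8,10-diacetoxy-4,5-epoxy-1-oxo-13-[(triethylsilyl)oxy]germacr-7(11)-en-12,6-olide
Conditions: Ac2O, DMAP, CH2Cl2, rt
Reagents that add atoms: acetic anhydride CC(=O)OC(C)=O
Why: DMAP-catalysed acetylation esterifies the secondary C8 hydroxyl and, more slowly, the tertiary C10 hydroxyl; no stereocentre is touched and the silyl ether, epoxide and lactone should survive these mildly basic conditions.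

Step 18
Reactants: 27 (4R,5R,6S,8S,10R)-8,10-diacetoxy-4,5-epoxy-1-oxo-13-[(triethylsilyl)oxy]germacr-7(11)-en-12,6-olide
Product: 28 (4R,5R,6S,8S,10R)-8,10-diacetoxy-4,5-epoxy-13-hydroxy-1-oxogermacr-7(11)-en-12,6-olide
Conditions: HF·pyridine, pyridine, THF, 0 °C
Reagents that add atoms: none
Why: Buffered fluoride cleavage of the primary triethylsilyl ether should leave the two acetates, the epoxide and the butenolide intact and give the target.

**Compound list**

1 | prenyl acetate (3-methylbut-2-en-1-yl acetate) | CC(C)=CCOC(C)=O | starting material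
2 | (E)-4-hydroxy-3-methylbut-2-en-1-yl acetate | OC/C(C)=C/COC(C)=O | intermediate
3 | (E)-4-bromo-3-methylbut-2-en-1-yl acetate | BrC/C(C)=C/COC(C)=O | intermediate
4 | acetoin (racemic 3-hydroxybutan-2-one) | CC(O)C(C)=O | starting material
5 | racemic 3-[(tert-butyldimethylsilyl)oxy]butan-2-one | CC(O[Si](C)(C)C(C)(C)C)C(C)=O | intermediate
6 | lithium enolate of 5, lithium 3-[(tert-butyldimethylsilyl)oxy]but-1-en-2-olate (not isolated) | C=C(O[Li])C(C)O[Si](C)(C)C(C)(C)C | intermediate
7 | (E)-7-[(tert-butyldimethylsilyl)oxy]-3-methyl-6-oxooct-2-en-1-yl acetate (racemic at the silyloxy carbon) | CC(O[Si](C)(C)C(C)(C)C)C(=O)CC/C(C)=C/COC(C)=O | intermediate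
8 | (E)-2-[(tert-butyldimethylsilyl)oxy]-8-hydroxy-6-methyloct-6-en-3-one | CC(O[Si](C)(C)C(C)(C)C)C(=O)CC/C(C)=C/CO | intermediate
9 | (E)-7-[(tert-butyldimethylsilyl)oxy]-3-methyl-6-oxooct-2-enal | CC(O[Si](C)(C)C(C)(C)C)C(=O)CC/C(C)=C/C=O | intermediate
10 | methyl propiolate | C#CC(=O)OC | starting material
11 | methylzinc acetylide of 10, methyl 3-(methylzincio)prop-2-ynoate (not isolated) | C[Zn]C#CC(=O)OC | intermediate
12 | methyl (4R,5E)-10-[(tert-butyldimethylsilyl)oxy]-4-hydroxy-6-methyl-9-oxoundec-5-en-2-ynoate (epimers at the silyloxy carbon) | CC(O[Si](C)(C)C(C)(C)C)C(=O)CC/C(C)=C/[C@@H](O)C#CC(=O)OC | intermediate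
13 | methyl (4R,5E)-4,10-dihydroxy-6-methyl-9-oxoundec-5-en-2-ynoate | CC(O)C(=O)CC/C(C)=C/[C@@H](O)C#CC(=O)OC | intermediate
14 | methyl (4S)-4-hydroxy-4-[(2R,3R)-3-(4-hydroxy-3-oxopentyl)-3-methyloxiran-2-yl]but-2-ynoate | CC(O)C(=O)CC[C@@]1(C)O[C@@H]1[C@@H](O)C#CC(=O)OC | intermediate
15 | methyl (2Z)-4-hydroxy-4-[(2R,3R)-3-(4-hydroxy-3-oxopentyl)-3-methyloxiran-2-yl]-2,3-bis(trimethylstannyl)but-2-enoate (carbinol centre spatially as in 14, formally 4R because of tin; not isolated) | CC(O)C(=O)CC[C@@]1(C)O[C@@H]1[C@@H](O)/C([Sn](C)(C)C)=C(/[Sn](C)(C)C)C(=O)OC | intermediate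
16 | 5-[(2R,3R)-3-(4-hydroxy-3-oxopentyl)-3-methyloxiran-2-yl]-3,4-bis(trimethylstannyl)furan-2(5H)-one (ring carbon 5 spatially as in 14, formally 5R; not isolated) | CC(O)C(=O)CC[C@@]1(C)O[C@@H]1[C@H]1OC(=O)C([Sn](C)(C)C)=C1[Sn](C)(C)C | intermediate
17 | 5-[(2R,3R)-3-(4-hydroxy-3-oxopentyl)-3-methyloxiran-2-yl]-3,4-diiodofuran-2(5H)-one (ring carbon 5 spatially as in 14, formally 5R because of iodine) | CC(O)C(=O)CC[C@@]1(C)O[C@@H]1[C@H]1OC(=O)C(I)=C1I | intermediate
18 | tributyl(1-ethoxyvinyl)stannane | CCCC[Sn](CCCC)(CCCC)C(=C)OCC | starting material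
19 | (5S)-4-(1-ethoxyvinyl)-5-[(2R,3R)-3-(4-hydroxy-3-oxopentyl)-3-methyloxiran-2-yl]-3-iodofuran-2(5H)-one | CC(O)C(=O)CC[C@@]1(C)O[C@@H]1[C@H]1OC(=O)C(I)=C1C(=C)OCC | intermediate
20 | (tributylstannyl)methanol | CCCC[Sn](CCCC)(CCCC)CO | starting material
21 | (5S)-4-(1-ethoxyvinyl)-3-(hydroxymethyl)-5-[(2R,3R)-3-(4-hydroxy-3-oxopentyl)-3-methyloxiran-2-yl]furan-2(5H)-one | CC(O)C(=O)CC[C@@]1(C)O[C@@H]1[C@H]1OC(=O)C(CO)=C1C(=C)OCC | intermediate
22 | (5S)-4-(1-ethoxyvinyl)-5-[(2R,3R)-3-(4-hydroxy-3-oxopentyl)-3-methyloxiran-2-yl]-3-{[(triethylsilyl)oxy]methyl}furan-2(5H)-one | CC(O)C(=O)CC[C@@]1(C)O[C@@H]1[C@H]1OC(=O)C(CO[Si](CC)(CC)CC)=C1C(=C)OCC | intermediate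
23 | (5S)-5-[(2R,3R)-3-(3,4-dioxopentyl)-3-methyloxiran-2-yl]-4-(1-ethoxyvinyl)-3-{[(triethylsilyl)oxy]methyl}furan-2(5H)-one | CC(=O)C(=O)CC[C@@]1(C)O[C@@H]1[C@H]1OC(=O)C(CO[Si](CC)(CC)CC)=C1C(=C)OCC | intermediate
24 | (4R,5R,6S,10R)-8-ethoxy-4,5-epoxy-10-hydroxy-1-oxo-13-[(triethylsilyl)oxy]germacra-7(11),8-dien-12,6-olide (not isolated) | CCOC1=C[C@@](C)(O)C(=O)CC[C@@]2(C)O[C@@H]2[C@H]2OC(=O)C(CO[Si](CC)(CC)CC)=C12 | intermediate
25 | (4R,5R,6S,10R)-4,5-epoxy-10-hydroxy-1,8-dioxo-13-[(triethylsilyl)oxy]germacr-7(11)-en-12,6-olide | O=C1C[C@@](C)(O)C(=O)CC[C@@]2(C)O[C@@H]2[C@H]2OC(=O)C(CO[Si](CC)(CC)CC)=C12 | intermediate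
26 | (4R,5R,6S,8S,10R)-4,5-epoxy-8,10-dihydroxy-1-oxo-13-[(triethylsilyl)oxy]germacr-7(11)-en-12,6-olide | O[C@H]1C[C@@](C)(O)C(=O)CC[C@@]2(C)O[C@@H]2[C@H]2OC(=O)C(CO[Si](CC)(CC)CC)=C12 | intermediate
27 | (4R,5R,6S,8S,10R)-8,10-diacetoxy-4,5-epoxy-1-oxo-13-[(triethylsilyl)oxy]germacr-7(11)-en-12,6-olide | CC(=O)O[C@H]1C[C@@](C)(OC(C)=O)C(=O)CC[C@@]2(C)O[C@@H]2[C@H]2OC(=O)C(CO[Si](CC)(CC)CC)=C12 | intermediate
28 | (4R,5R,6S,8S,10R)-8,10-diacetoxy-4,5-epoxy-13-hydroxy-1-oxogermacr-7(11)-en-12,6-olide (CNP0266633.2) | CC(=O)O[C@H]1C[C@@](C)(OC(C)=O)C(=O)CC[C@@]2(C)O[C@@H]2[C@H]2OC(=O)C(CO)=C12 | target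

**Step count and risks**

Total step count: 18. Longest linear sequence: 17 steps (prenyl acetate to the target: steps 1, 2 and 4 to 18; step 3 is a one-step side branch).

Steps most likely to fail:

1. Step 15 (key step). Oligomerisation may compete with ring closure, the enol ether may attack the C1 carbonyl, the Lewis acid may open the epoxide, or the tertiary aldol may cleave by retro-aldol reaction during hydrolysis. Fallback with known chemistry, changing from Lewis-acid catalysis to a regiospecific metal enolate: from 23, NBS in THF–water at 0 °C converts the enol ether into the bromo ketone F1. Slow addition of F1 to activated zinc in THF at rt under high dilution forms the zinc enolate, and its intramolecular Reformatsky addition to the C10 carbonyl returns to the route at 25. Without catalyst control the C10 epimers would have to be separated at that stage.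

2. Step 16. Hydride may also reduce the C1 ketone, or be delivered to the wrong face of C8. Fallback, changing from reagent control to internal delivery followed by inversion: from 25, hydroxyl-directed reduction with Me4NBH(OAc)3 in MeCN–AcOH at −30 °C reduces only a ketone that can accept hydride through a six-membered boron chelate and should give the 1,3-anti diol F2 (8R). A Mitsunobu reaction of its secondary hydroxyl with acetic acid (PPh3, DIAD, toluene, 0 °C) inverts C8 and gives the 8S monoacetate F3. DMAP-catalysed acetylation of the remaining tertiary hydroxyl with Ac2O rejoins the route at 27.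

3. Step 12. Transfer of the sp3 carbon from tin to palladium may be slow at the hindered α-iodide, so that protodeiodination or loss of the enol ether on prolonged heating takes over. Fallback, changing the C13 source to carbon monoxide: from 19, reductive carbonylation of the vinyl iodide (CO at 1 atm, Bu3SnH by slow addition, Pd(PPh3)4, THF, 50 °C) gives the aldehyde F4. Aldehyde-selective reduction with LiAlH(O-t-Bu)3 in THF at −78 °C rejoins the route at 21.

Further compounds

F1 | step 15 | (5S)-4-(bromoacetyl)-5-[(2R,3R)-3-(3,4-dioxopentyl)-3-methyloxiran-2-yl]-3-{[(triethylsilyl)oxy]methyl}furan-2(5H)-one | CC(=O)C(=O)CC[C@@]1(C)O[C@@H]1[C@H]1OC(=O)C(CO[Si](CC)(CC)CC)=C1C(=O)CBr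
F2 | step 16 | (4R,5R,6S,8R,10R)-4,5-epoxy-8,10-dihydroxy-1-oxo-13-[(triethylsilyl)oxy]germacr-7(11)-en-12,6-olide | O[C@@H]1C[C@@](C)(O)C(=O)CC[C@@]2(C)O[C@@H]2[C@H]2OC(=O)C(CO[Si](CC)(CC)CC)=C12
F3 | step 16 | (4R,5R,6S,8S,10R)-8-acetoxy-4,5-epoxy-10-hydroxy-1-oxo-13-[(triethylsilyl)oxy]germacr-7(11)-en-12,6-olide | CC(=O)O[C@H]1C[C@@](C)(O)C(=O)CC[C@@]2(C)O[C@@H]2[C@H]2OC(=O)C(CO[Si](CC)(CC)CC)=C12
F4 | step 12 | (5S)-4-(1-ethoxyvinyl)-5-[(2R,3R)-3-(4-hydroxy-3-oxopentyl)-3-methyloxiran-2-yl]-2-oxo-2,5-dihydrofuran-3-carbaldehyde | CC(O)C(=O)CC[C@@]1(C)O[C@@H]1[C@H]1OC(=O)C(C=O)=C1C(=C)OCC
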